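**Plan**
Numbering: lactone O1, C2(=O), C3(CH3), C4(OH), C5; chain C6 (ylidene CH) to C14 (CH2 on furan ring A); ring B is the terminal 3-furyl.
Cuts, in retrosynthetic order: the C4 O–CH3 bond (methyl kept as protection), the C5=C6 unsaturation, the lactone bond O1–C2 (back to a 4-hydroxycyclobutenone), C5–C6 (alkyllithium plus 3-methoxy-4-methylcyclobutenedione), C8–C9 (alkylzinc plus dienyl iodide), C9=C10, C11=C12, C14–ring A, and the bond from the inter-ring CH2 to ring B.
Enabling feature: C2–C5 of the butenolide, with CH3 on C3 and oxygen on C2, C4 and C5, are the four carbons of a methoxy(methyl)cyclobutenedione that carries the chain on one former carbonyl carbon.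
Forward: rings A and B are joined and extended to an E,E-dienyl iodide (C9–C14); the C6–C8 unit is coupled on at C8–C9; the C6 iodide is lithiated and added to the cyclobutenedione; the butenolide ring is formed last by thermal ring expansion, then C5=C6 is introduced and the O-methyl removed.
Stereochemistry: C7 (S) comes from methyl (R)-3-hydroxy-2-methylpropanoate; the two E alkenes come from a stabilised Wittig reaction and a Takai olefination; the Z ylidene comes from the selenoxide elimination.

Key step: step 15

Notation: Q = (2S,4E,6E)-9-[5-(furan-3-ylmethyl)furan-3-yl]-2,6-dimethylnona-4,6-dien-1-yl, bonded through its C1 (C6 of the target numbering).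
Assumption: the carbinol carbon of 23 and C5 of 26 and 28 are carried as epimer mixtures, because both centres become sp2 when C5=C6 is formed.

Step 1
Reactants: 1 3-bromofuran; 2 4-bromofuran-2-carbaldehyde
Product: 4 (4-bromofuran-2-yl)(furan-3-yl)methanol (racemic), via furan-3-yllithium 3 (not isolated)
Conditions: 1, n-BuLi, THF, −78 °C; then 2, −78 °C; aq. NH4Cl
Reagents that add atoms: none
Why: Bromine–lithium exchange on 3-bromofuran at −78 °C gives 3 without migration of lithium to C2, and its 1,2-addition to the aldehyde of 2 should outrun exchange with the ring bromide; the carbinol centre is racemic and disappears in step 2.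

Step 2
Reactants: 4 (4-bromofuran-2-yl)(furan-3-yl)methanol
Product: 5 4-bromo-2-(furan-3-ylmethyl)furan
Conditions: Et3SiH (3 equiv), CF3CO2H, CH2Cl2, −20 → 0 °C
Reagents that add atoms: none
Why: Ionic hydrogenation, in which acid ionises the carbinol to a cation stabilised by both furan rings and Et3SiH delivers hydride to it, the cold silane-rich medium keeping the cation from alkylating a second furan.

Step 3
Reactants: 5 4-bromo-2-(furan-3-ylmethyl)furan
Product: 7 3-[5-(furan-3-ylmethyl)furan-3-yl]propan-1-ol, via furyllithium 6 (not isolated)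
Conditions: n-BuLi, THF, −78 °C; then oxetane, BF3·OEt2, −78 °C; aq. NH4Cl
Reagents that add atoms: oxetane, C1COC1
Why: Bromine–lithium exchange at −78 °C should be faster than deprotonation of the CH2 between the furans, and the 3-furyllithium 6 opens BF3-activated oxetane (Lewis acid-promoted oxetane opening by an organolithium), adding C14, C13 and C12 in one operation.

Step 4
Reactants: 7 3-[5-(furan-3-ylmethyl)furan-3-yl]propan-1-ol
Product: 8 3-[5-(furan-3-ylmethyl)furan-3-yl]propanal
Conditions: Dess–Martin periodinane, NaHCO3, CH2Cl2, 0 → 25 °C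
Reagents that add atoms: none
Why: Buffered Dess–Martin oxidation takes the primary alcohol to the aldehyde under neutral conditions that leave both furans untouched.

Step 5
Reactants: 8 3-[5-(furan-3-ylmethyl)furan-3-yl]propanal
Product: 9 (2E)-5-[5-(furan-3-ylmethyl)furan-3-yl]-2-methylpent-2-enal
Conditions: Ph3P=C(CH3)CHO, toluene, 90 °C
Reagents that add atoms: 2-(triphenylphosphoranylidene)propanal, CC(C=O)=P(c1ccccc1)(c1ccccc1)c1ccccc1
Why: Wittig olefination with the formyl-stabilised ylide should give the E trisubstituted enal (C11=C12), because the stabilised ylide adds reversibly and collapses through the less crowded oxaphosphetane.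

Step 6
Reactants: 9 (2E)-5-[5-(furan-3-ylmethyl)furan-3-yl]-2-methylpent-2-enal
Product: 10 2-(furan-3-ylmethyl)-4-[(3E,5E)-6-iodo-4-methylhexa-3,5-dien-1-yl]furan
Conditions: CrCl2 (6 equiv), CHI3 (2 equiv), THF/1,4-dioxane 1:6, 0 → 25 °C, dark
Reagents that add atoms: iodoform, IC(I)I
Why: Takai olefination, in which the geminal dichromium species from CHI3 and CrCl2 adds to the aldehyde and eliminates to the E vinyl iodide (C9=C10), dioxane favouring the E isomer and the furans and trisubstituted alkene being inert to divalent chromium.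

Step 7
Reactants: 11 methyl (R)-3-hydroxy-2-methylpropanoate
Product: 12 methyl (R)-3-[(tert-butyldimethylsilyl)oxy]-2-methylpropanoate
Conditions: TBSCl, imidazole, CH2Cl2, 0 → 25 °C
Reagents that add atoms: tert-butyldimethylsilyl chloride, CC(C)(C)[Si](C)(C)Cl
Why: Standard silylation of the primary alcohol with a base too weak to epimerise the centre next to the ester; this oxygen-bearing carbon becomes C6.

Step 8
Reactants: 12 methyl (R)-3-[(tert-butyldimethylsilyl)oxy]-2-methylpropanoate
Product: 13 (S)-3-[(tert-butyldimethylsilyl)oxy]-2-methylpropan-1-ol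
Conditions: i-Bu2AlH (2.3 equiv), CH2Cl2, −78 → 0 °C; aq. potassium sodium tartrate
Reagents that add atoms: none
Why: Hydride reduction of the ester to the primary alcohol (future C8) at low temperature proceeds without enolisation or silyl migration, so the methyl-bearing centre is kept; the descriptor changes only through the priority rules.

Step 9
Reactants: 13 (S)-3-[(tert-butyldimethylsilyl)oxy]-2-methylpropan-1-ol
Product: 14 (R)-tert-butyl(3-iodo-2-methylpropoxy)dimethylsilane
Conditions: I2, PPh3, imidazole, CH2Cl2, 0 → 25 °C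
Reagents that add atoms: iodine, II
Why: Garegg–Samuelsson iodination, in which iodide displaces the alkoxyphosphonium group by SN2 at the primary carbon, one bond away from the untouched stereocentre.

Step 10
Reactants: 14 (R)-tert-butyl(3-iodo-2-methylpropoxy)dimethylsilane; 10 2-(furan-3-ylmethyl)-4-[(3E,5E)-6-iodo-4-methylhexa-3,5-dien-1-yl]furan
Product: 16 tert-butyldimethylsilyl ether Q–OSi(CH3)2C(CH3)3, via alkylzinc iodide 15 (not isolated)
Conditions: 14, Zn dust (activated with BrCH2CH2Br/Me3SiCl), LiCl, THF, 40 °C; then 10, Pd(PPh3)4 (5 mol %), THF, 25 °C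
Reagents that add atoms: none
Why: Zinc inserts into the primary C–I bond to give the silyl ether-tolerant alkylzinc 15, and Negishi sp3–sp2 coupling under zerovalent palladium forms C8–C9 with retention of the E,E geometry of 10, reductive elimination outpacing β-hydride elimination for a primary alkylzinc.

Step 11
Reactants: 16 silyl ether Q–OSi(CH3)2C(CH3)3
Product: 17 alcohol Q–OH
Conditions: Bu4NF, THF, 0 → 25 °C
Reagents that add atoms: none
Why: Fluoride-mediated desilylation cleaves the Si–O bond under conditions harmless to the furans and the diene.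

Step 12
Reactants: 17 alcohol Q–OH
Product: 18 iodide Q–I
Conditions: I2, PPh3, imidazole, CH2Cl2, 0 °C, dark
Reagents that add atoms: iodine, II
Why: Garegg–Samuelsson iodination at the primary C6 carbon by SN2, short and cold enough that iodine should not engage the diene, with C7 untouched.

Step 13
Reactants: 19 dimethyl squarate
Product: 21 3-methoxy-4-methylcyclobut-3-ene-1,2-dione, via hydroxycyclobutenone 20 (not isolated)
Conditions: MeLi (1.05 equiv), THF, −78 °C; aq. NH4Cl; then conc. HCl (cat.), CH2Cl2, 25 °C
Reagents that add atoms: methyllithium, [Li]C; water, O (its oxygen becomes the new carbonyl oxygen while the carbinol oxygen leaves as water)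
Why: 1,2-Addition of MeLi to one squarate carbonyl gives 20, and acid then ionises the tertiary carbinol to a methoxy-stabilised cyclobutenyl cation that takes up water at the former enol ether carbon and loses methanol (the known squarate to alkylcyclobutenedione sequence).

Step 14
Reactants: 18 iodide Q–I; 21 3-methoxy-4-methylcyclobut-3-ene-1,2-dione
Product: 23 4-hydroxy-3-methoxy-2-methyl-4-Q-cyclobut-2-en-1-one (both carbinol epimers), via alkyllithium 22 (not isolated)
Conditions: 18, t-BuLi (2.1 equiv), Et2O/pentane, −78 °C; cannulated into 21 (1.3 equiv), THF, −78 °C; aq. NH4Cl at −78 °C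
Reagents that add atoms: none
Why: Iodine–lithium exchange on a primary iodide with two equivalents of t-BuLi is near-instantaneous at −78 °C and should spare the diene and furan C–H bonds, and 22 adds 1,2 to the carbonyl of 21 next to the methoxy-bearing carbon because the other carbonyl is deactivated as a vinylogous ester; the new carbinol centre forms as both epimers, which is immaterial.

Step 15
Reactants: 23 4-hydroxy-3-methoxy-2-methyl-4-Q-cyclobut-2-en-1-one
Product: 26 4-methoxy-3-methyl-5-Q-furan-2(5H)-one (both C5 epimers), via hydroxy vinylketene 24 (not isolated), via 2-hydroxyfuran tautomer 25 (not isolated)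
Conditions: p-xylene (0.02 M), 138 °C (reflux), argon
Reagents that add atoms: none
Why: Heat opens the strained cyclobutenone of 23 by conrotatory 4π-electrocyclic cleavage of the bond between the carbonyl carbon and the carbinol carbon (the future C2 and C5), giving the (2-hydroxyvinyl)ketene 24. The opening is reversible, and although outward rotation of the hydroxyl is electronically preferred, only the rotamer with the hydroxyl turned inward has a forward path: its oxygen adds to the sp ketene carbon in a 5-exo-dig closure that forms O1–C2 and the five-membered ring as the 2-hydroxyfuran 25, which tautomerises by protonation at C5 to the conjugated methyl tetronate 26. The closest known reaction type is the thermal ring expansion of squarate-derived 4-alkyl-4-hydroxycyclobutenones to 2(5H)-furanones. C5 is created in the tautomerisation with no control element and is accepted as both epimers because it becomes sp2 in step 17, while C7 is not involved. The selectivity needed is positional (methyl on C3, methoxy on C4) and chemoselective: the first is fixed by the carbonyl selectivity of step 14, the second by the sp3 nature of C6, which gives the ketene no aryl or alkenyl partner for a competing ring closure, and by high dilution, which disfavours bimolecular ketene reactions with the remote diene and furans.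

Step 16
Reactants: 26 4-methoxy-3-methyl-5-Q-furan-2(5H)-one
Product: 28 4-methoxy-3-methyl-5-(phenylselanyl)-5-Q-furan-2(5H)-one (both C5 epimers), via lithium dienolate 27 (not isolated)
Conditions: LiN(i-Pr)2 (1.1 equiv), THF, −78 °C; then PhSeBr (1.1 equiv), −78 °C
Reagents that add atoms: phenylselenenyl bromide, Br[Se]c1ccccc1
Why: The amide base removes the C5 proton (γ to the carbonyl and α to O1) to give the 2-furanolate 27, which should be selenenylated at C5 because that restores the conjugated methoxy butenolide (γ-selenenylation of a dienolate); the quaternary centre forms without control and is erased in step 17.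

Step 17
Reactants: 28 4-methoxy-3-methyl-5-(phenylselanyl)-5-Q-furan-2(5H)-one
Product: 30 (5Z)-5-{(2S,4E,6E)-9-[5-(furan-3-ylmethyl)furan-3-yl]-2,6-dimethylnona-4,6-dien-1-ylidene}-4-methoxy-3-methylfuran-2(5H)-one, via selenoxide 29 (not isolated)
Conditions: mCPBA (1.05 equiv), CH2Cl2, −78 °C; then i-Pr2NH, −78 → 25 °C
Reagents that add atoms: none
Why: Oxidation at selenium is far faster than epoxidation of the diene at −78 °C, and the selenoxide 29 undergoes syn-elimination on warming, C6–H being the only β-hydrogen and the transition state that keeps C7 away from the C4 methoxy group leading to the Z ylidene, while the amine keeps benzeneselenenic acid from adding to the alkenes.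

Step 18
Reactants: 30 Z-ylidene methyl tetronate
Product: 31 (5Z)-5-{(2S,4E,6E)-9-[5-(furan-3-ylmethyl)furan-3-yl]-2,6-dimethylnona-4,6-dien-1-ylidene}-4-hydroxy-3-methylfuran-2(5H)-one (target)
Conditions: NaSEt (3 equiv), DMF, 25 → 50 °C; then cold 1 M HCl to pH 3
Reagents that add atoms: none
Why: The thiolate attacks the O-methyl carbon by SN2 with the tetronate (a vinylogous carboxylate) as leaving group, so the ether should be cleaved without touching the lactone, the ylidene geometry or C7, and brief cold acidification liberates the tetronic acid.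

**Compound list**
1 | 3-bromofuran | Brc1ccoc1 | starting material
2 | 4-bromofuran-2-carbaldehyde | O=Cc1cc(Br)co1 | starting material
3 | furan-3-yllithium | [Li]c1ccoc1 | intermediate (not isolated)
4 | (4-bromofuran-2-yl)(furan-3-yl)methanol, racemic | OC(c1ccoc1)c1cc(Br)co1 | intermediate
5 | 4-bromo-2-(furan-3-ylmethyl)furan | Brc1coc(Cc2ccoc2)c1 | intermediate
6 | [5-(furan-3-ylmethyl)furan-3-yl]lithium | [Li]c1coc(Cc2ccoc2)c1 | intermediate (not isolated)
7 | 3-[5-(furan-3-ylmethyl)furan-3-yl]propan-1-ol | OCCCc1coc(Cc2ccoc2)c1 | intermediate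
8 | 3-[5-(furan-3-ylmethyl)furan-3-yl]propanal | O=CCCc1coc(Cc2ccoc2)c1 | intermediate
9 | (2E)-5-[5-(furan-3-ylmethyl)furan-3-yl]-2-methylpent-2-enal | O=C/C(C)=C/CCc1coc(Cc2ccoc2)c1 | intermediate
10 | 2-(furan-3-ylmethyl)-4-[(3E,5E)-6-iodo-4-methylhexa-3,5-dien-1-yl]furan | I/C=C/C(C)=C/CCc1coc(Cc2ccoc2)c1 | intermediate
11 | methyl (R)-3-hydroxy-2-methylpropanoate | C[C@H](CO)C(=O)OC | starting material
12 | methyl (R)-3-[(tert-butyldimethylsilyl)oxy]-2-methylpropanoate | C[C@H](CO[Si](C)(C)C(C)(C)C)C(=O)OC | intermediate
13 | (S)-3-[(tert-butyldimethylsilyl)oxy]-2-methylpropan-1-ol | C[C@H](CO[Si](C)(C)C(C)(C)C)CO | intermediate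
14 | (R)-tert-butyl(3-iodo-2-methylpropoxy)dimethylsilane | C[C@H](CO[Si](C)(C)C(C)(C)C)CI | intermediate
15 | {(2R)-3-[(tert-butyldimethylsilyl)oxy]-2-methylpropyl}zinc iodide | C[C@H](CO[Si](C)(C)C(C)(C)C)C[Zn]I | intermediate (not isolated)
16 | tert-butyl{[(2S,4E,6E)-9-[5-(furan-3-ylmethyl)furan-3-yl]-2,6-dimethylnona-4,6-dien-1-yl]oxy}dimethylsilane | C[C@H](CO[Si](C)(C)C(C)(C)C)C/C=C/C(C)=C/CCc1coc(Cc2ccoc2)c1 | intermediate
17 | (2S,4E,6E)-9-[5-(furan-3-ylmethyl)furan-3-yl]-2,6-dimethylnona-4,6-dien-1-ol | OC[C@@H](C)C/C=C/C(C)=C/CCc1coc(Cc2ccoc2)c1 | intermediate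
18 | 2-(furan-3-ylmethyl)-4-[(3E,5E,8S)-9-iodo-4,8-dimethylnona-3,5-dien-1-yl]furan | IC[C@@H](C)C/C=C/C(C)=C/CCc1coc(Cc2ccoc2)c1 | intermediate
19 | dimethyl squarate (3,4-dimethoxycyclobut-3-ene-1,2-dione) | COC1=C(OC)C(=O)C1=O | starting material
20 | 4-hydroxy-2,3-dimethoxy-4-methylcyclobut-2-en-1-one | COC1=C(OC)C(C)(O)C1=O | intermediate (not isolated)
21 | 3-methoxy-4-methylcyclobut-3-ene-1,2-dione | COC1=C(C)C(=O)C1=O | intermediate
22 | [(2R,4E,6E)-9-[5-(furan-3-ylmethyl)furan-3-yl]-2,6-dimethylnona-4,6-dien-1-yl]lithium (same spatial arrangement at C7 as 18; the descriptor changes because CH2Li ranks below the allylic CH2) | [Li]C[C@@H](C)C/C=C/C(C)=C/CCc1coc(Cc2ccoc2)c1 | intermediate (not isolated)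
23 | 4-hydroxy-3-methoxy-2-methyl-4-{(2S,4E,6E)-9-[5-(furan-3-ylmethyl)furan-3-yl]-2,6-dimethylnona-4,6-dien-1-yl}cyclobut-2-en-1-one, both carbinol epimers | CC1=C(OC)C(O)(C[C@@H](C)C/C=C/C(C)=C/CCc2coc(Cc3ccoc3)c2)C1=O | intermediate
24 | (3E,5S,7E,9E)-12-[5-(furan-3-ylmethyl)furan-3-yl]-4-hydroxy-3-methoxy-2,5... simplified: the ketene O=C=C(CH3)–C(OCH3)=C(OH)–Q with the hydroxyl cis to the ketenyl carbon | O=C=C(C)/C(OC)=C(\O)C[C@@H](C)C/C=C/C(C)=C/CCc1coc(Cc2ccoc2)c1 | intermediate (not isolated)
25 | 4-methoxy-3-methyl-5-Q-furan-2-ol (Q as defined above) | Cc1c(O)oc(C[C@@H](C)C/C=C/C(C)=C/CCc2coc(Cc3ccoc3)c2)c1OC | intermediate (not isolated)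
26 | 5-{(2S,4E,6E)-9-[5-(furan-3-ylmethyl)furan-3-yl]-2,6-dimethylnona-4,6-dien-1-yl}-4-methoxy-3-methylfuran-2(5H)-one, both C5 epimers | CC1=C(OC)C(C[C@@H](C)C/C=C/C(C)=C/CCc2coc(Cc3ccoc3)c2)OC1=O | intermediate
27 | lithium 4-methoxy-3-methyl-5-Q-furan-2-olate | Cc1c(O[Li])oc(C[C@@H](C)C/C=C/C(C)=C/CCc2coc(Cc3ccoc3)c2)c1OC | intermediate (not isolated)
28 | 5-{(2S,4E,6E)-9-[5-(furan-3-ylmethyl)furan-3-yl]-2,6-dimethylnona-4,6-dien-1-yl}-4-methoxy-3-methyl-5-(phenylselanyl)furan-2(5H)-one, both C5 epimers | CC1=C(OC)C([Se]c2ccccc2)(C[C@@H](C)C/C=C/C(C)=C/CCc2coc(Cc3ccoc3)c2)OC1=O | intermediate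
29 | the Se-oxide of 28 (5-benzeneseleninyl lactone) | CC1=C(OC)C([Se](=O)c2ccccc2)(C[C@@H](C)C/C=C/C(C)=C/CCc2coc(Cc3ccoc3)c2)OC1=O | intermediate (not isolated)
30 | (5Z)-5-{(2S,4E,6E)-9-[5-(furan-3-ylmethyl)furan-3-yl]-2,6-dimethylnona-4,6-dien-1-ylidene}-4-methoxy-3-methylfuran-2(5H)-one | CC1=C(OC)/C(=C/[C@@H](C)C/C=C/C(C)=C/CCc2coc(Cc3ccoc3)c2)OC1=O | intermediate
31 | (5Z)-5-{(2S,4E,6E)-9-[5-(furan-3-ylmethyl)furan-3-yl]-2,6-dimethylnona-4,6-dien-1-ylidene}-4-hydroxy-3-methylfuran-2(5H)-one | CC1=C(O)/C(=C/[C@@H](C)C/C=C/C(C)=C/CCc2coc(Cc3ccoc3)c2)OC1=O | target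

**Step count**
Total: 18 steps. Longest linear sequence: 14 steps (steps 1–6, 10–12, 14–18, from 3-bromofuran and 4-bromofuran-2-carbaldehyde).

**Steps most likely to fail**

Step 17. The selenoxide is allylic (Se–C5–C4=C3), so a [2,3]-sigmatropic shift to the C3 selenenate may compete with syn-elimination, and the elimination may discriminate poorly between the two ylidene geometries. The fallback sets out from 26. The dienolate 27 is generated as in step 16 and brominated at C5 with 1,2-dibromo-1,1,2,2-tetrachloroethane (THF, −78 °C) to give the 5-bromo lactone F1. DBU (CH2Cl2, 0 → 25 °C) then removes hydrogen bromide in a base-mediated elimination toward C6, which should favour the less crowded Z ylidene. The route is rejoined at 30.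

Step 14. Proton transfer from the doubly activated CH2 between the furans to t-BuLi or to 22, addition of t-BuLi to the diene, or enolisation of 21 through its ring methyl group may consume material before the C5–C6 bond forms. The fallback sets out from 18 and reverses the polarity. 4-Methoxy-3-methylfuran-2(5H)-one is lithiated at C5 with LiN(i-Pr)2 (THF, −78 °C) and alkylated with 18 in THF/DMPU (−78 → 0 °C), a known C5-alkylation of methyl tetronates. This delivers 26 directly, where the route is rejoined, and makes no new compound (F0). It gives up the ring expansion for that material.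

Step 15. The productive opening with the hydroxyl turned inward is the minor channel, so during prolonged heating the ketene may be lost to oligomerisation or the diene and furans may degrade. The fallback sets out from 17. Buffered Dess–Martin oxidation gives the α-methyl aldehyde F2, which is used at once to limit epimerisation at C7. Aldol addition of C5-lithiated 4-methoxy-3-methylfuran-2(5H)-one (LiN(i-Pr)2, THF, −78 °C) gives the β-hydroxy lactone F3 as a diastereomer mixture. Mesylation (MsCl, Et3N, CH2Cl2, 0 °C) gives the mesylate F4, and E1cB elimination with DBU should give the Z ylidene. The route is rejoined at 30.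

Further compounds
F1 | step 17 | 5-bromo-5-{(2S,4E,6E)-9-[5-(furan-3-ylmethyl)furan-3-yl]-2,6-dimethylnona-4,6-dien-1-yl}-4-methoxy-3-methylfuran-2(5H)-one, both C5 epimers | CC1=C(OC)C(Br)(C[C@@H](C)C/C=C/C(C)=C/CCc2coc(Cc3ccoc3)c2)OC1=O
F0 | step 14 | none | none
F2 | step 15 | (2S,4E,6E)-9-[5-(furan-3-ylmethyl)furan-3-yl]-2,6-dimethylnona-4,6-dienal | O=C[C@@H](C)C/C=C/C(C)=C/CCc1coc(Cc2ccoc2)c1
F3 | step 15 | 5-{(2S,4E,6E)-9-[5-(furan-3-ylmethyl)furan-3-yl]-1-hydroxy-2,6-dimethylnona-4,6-dien-1-yl}-4-methoxy-3-methylfuran-2(5H)-one, diastereomer mixture at C5 and the carbinol carbon | CC1=C(OC)C(C(O)[C@@H](C)C/C=C/C(C)=C/CCc2coc(Cc3ccoc3)c2)OC1=O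
F4 | step 15 | methanesulfonate of F3 at the side-chain hydroxyl | CC1=C(OC)C(C(OS(C)(=O)=O)[C@@H](C)C/C=C/C(C)=C/CCc2coc(Cc3ccoc3)c2)OC1=O
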